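**Retrosynthetic overview**

1. Numbering: core O1, C2, C3, C3a, C4–C7, C7a; chain C1′–C12′ counted from C3a. The last disconnection is C5′–C6′: a nickel-electrocatalytic decarboxylative alkenylation joins the N-acyloxyphthalimide of the core-bearing C5′-carboxylic acid (C5′ radical after loss of CO2) to (E)-1-iodo-2,6-dimethylhepta-1,5-diene and gives the unprotected target directly.
2. Enabling feature: C5′ is a heteroatom-free sp3 CH2 bonded directly to the vinylic C6′–H of the E-trisubstituted C6′=C7′ alkene and insulated from C2′=C3′ by C4′; neither atom is stereogenic, so the bond maps onto a primary radical plus an alkenyl iodide whose geometry is transferred with retention.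
3. The same coupling type makes C1′–C2′ one stage earlier (core acetic acid ester + (E)-5-iodo-4-methylpent-4-en-1-ol); oxidation of the CH2OH end then supplies the carboxyl for the final coupling.
4. Core: in the core acetic acid the quaternary C3a carries two CH2–C(=O) arms (C3–C2 of the lactone and the arm ending at C1′), so it comes from an achiral bis(acetate) made by double α′-alkylation of 1,4-dioxaspiro[4.5]dec-6-en-8-one; CBS reduction sets C7a and lactonisation onto the cis arm fixes C3a.
5. Ring order: the six-membered carbocycle is purchased; the γ-lactone ring (O1–C2–C3–C3a–C7a) is closed in step 3, in the same operation that unmasks the C5 enone; no ring is formed after that.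

Key step: step 11

Remark: the enone ketal, pent-4-yn-1-ol and 6-methylhept-5-en-2-one are taken as catalogue compounds; spiro-ketal atoms C8, C9, C10, C5, C6, C7 become core atoms C7a, C3a, C4, C5, C6, C7.

**Route**

Step 1
Reactants: 1 1,4-dioxaspiro[4.5]dec-6-en-8-one; 2 tert-butyl bromoacetate (two equivalents in total)
Product: 4 di-tert-butyl 2,2′-(8-oxo-1,4-dioxaspiro[4.5]dec-6-ene-9,9-diyl)diacetate (achiral), via mono-alkylated enone 3 (not isolated)
Conditions: LDA (1.05 equiv), THF, −78 °C; 2 (1.0 equiv), −78 → 0 °C; LDA (1.1 equiv), −78 → 0 °C; 2 (1.2 equiv), DMPU, −78 °C → rt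
Reagents that add atoms: none
Why: Enolate alkylation (α′-alkylation of a cross-conjugated enone dienolate): C9 is the only enolisable position of 1 (C6 and C7 are vinylic, C5 has no hydrogen), so two successive deprotonation/alkylation cycles with the activated bromide must build the quaternary carbon there, the second enolate being allowed to equilibrate to the ketone dienolate before 2 is added, and the two identical arms keep 4 achiral.

Step 2
Reactants: 4 di-tert-butyl 2,2′-(8-oxo-1,4-dioxaspiro[4.5]dec-6-ene-9,9-diyl)diacetate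
Product: 5 di-tert-butyl 2,2′-[(8R)-8-hydroxy-1,4-dioxaspiro[4.5]dec-6-ene-9,9-diyl]diacetate
Conditions: (S)-2-methyl-CBS-oxazaborolidine (0.2–1.0 equiv), BH3·SMe2, THF, −30 °C; MeOH quench
Reagents that add atoms: none
Why: Corey–Bakshi–Shibata 1,2-reduction of the enone: with the fully substituted C9 as the large and the C7 vinyl as the small flank the (S)-catalyst is expected to give the 8R allylic alcohol (sense to be confirmed by Mosher ester analysis, the (R)-catalyst being used if it is reversed), and this single centre is the only source of chirality in the route; tert-butyl esters and ketal are inert to borane at this temperature.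

Step 3
Reactants: 5 di-tert-butyl 2,2′-[(8R)-8-hydroxy-1,4-dioxaspiro[4.5]dec-6-ene-9,9-diyl]diacetate
Product: 7 2-[(3aS,7aR)-2,5-dioxo-3,4,5,7a-tetrahydro-1-benzofuran-3a(2H)-yl]acetic acid, via hydroxy enone diacid 6 (not isolated)
Conditions: TFA/H2O (9:1), 0 °C → rt; evaporation
Reagents that add atoms: water, O
Why: Acidolysis of both tert-butyl esters and ketal hydrolysis unveil hydroxy enone diacid 6, whose Fischer lactonisation (diastereotopic-group-selective and reversible under these conditions) closes the γ-lactone by 5-exo-trig acyl substitution with the acetic acid arm cis to the C7a–OH because the cis-fused bicycle is the thermodynamic one, so the C7a centre fixes the formerly prochiral C3a; water is present from the start so that the electron-poor enone suppresses ionisation of the allylic C7a–O bond, which is retained.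

Step 4
Reactants: 7 2-[(3aS,7aR)-2,5-dioxo-3,4,5,7a-tetrahydro-1-benzofuran-3a(2H)-yl]acetic acid
Product: 8 1,3-dioxoisoindolin-2-yl 2-[(3aR,7aR)-2,5-dioxo-3,4,5,7a-tetrahydro-1-benzofuran-3a(2H)-yl]acetate
Conditions: N-hydroxyphthalimide, DIC, DMAP (cat.), CH2Cl2, 0 °C → rt
Reagents that add atoms: N-hydroxyphthalimide, O=C1c2ccccc2C(=O)N1O
Why: Carbodiimide (Steglich-type) esterification of the free acid with N-hydroxyphthalimide gives the redox-active ester under neutral conditions that do not touch the γ-acyloxy enone.

Step 5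
Reactants: 9 pent-4-yn-1-ol
Product: 11 (E)-5-iodo-4-methylpent-4-en-1-ol, via alkenylalane 10 (not isolated)
Conditions: Me3Al (3 equiv), Cp2ZrCl2 (0.25 equiv), CH2Cl2, 0 °C → rt; then I2, THF, −30 → 0 °C
Reagents that add atoms: trimethylaluminium, C[Al](C)C; iodine, II
Why: Zirconium-catalysed carboalumination (Negishi) adds Me and Al syn across the terminal alkyne with methyl on the internal carbon, and iodinolysis of the C–Al bond with retention gives the E vinyl iodide; the hydroxyl is carried as its aluminium alkoxide.

Step 6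
Reactants: 8 1,3-dioxoisoindolin-2-yl 2-[(3aR,7aR)-2,5-dioxo-3,4,5,7a-tetrahydro-1-benzofuran-3a(2H)-yl]acetate; 11 (E)-5-iodo-4-methylpent-4-en-1-ol
Product: 12 (3aR,7aR)-3a-[(2E)-6-hydroxy-3-methylhex-2-en-1-yl]-3a,4-dihydro-1-benzofuran-2,5(3H,7aH)-dione
Conditions: 8 (1 equiv), 11 (2 equiv), NiCl2·6H2O (10–20 mol %), 2,2′-bipyridine, AgNO3 (sub-stoichiometric, deposits Ag nanoparticles on the cathode), DMF, undivided cell, (+)Mg/(−)RVC, constant current, rt, argon
Reagents that add atoms: none
Why: Ni-electrocatalytic decarboxylative alkenylation (reductive coupling of a redox-active ester with an alkenyl iodide): single-electron reduction of 8 releases CO2 and the primary C1′ radical, which is captured by the alkenyl–nickel species from 11 and reductively eliminated with retention of the E geometry, free hydroxyl groups being tolerated in reductive nickel cross-electrophile couplings.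

Step 7
Reactants: 12 (3aR,7aR)-3a-[(2E)-6-hydroxy-3-methylhex-2-en-1-yl]-3a,4-dihydro-1-benzofuran-2,5(3H,7aH)-dione
Product: 13 (4E)-6-[(3aR,7aR)-2,5-dioxo-3,4,5,7a-tetrahydro-1-benzofuran-3a(2H)-yl]-4-methylhex-4-enoic acid
Conditions: TEMPO (0.2 equiv), PhI(OAc)2 (2.2 equiv), MeCN/H2O (1:1), rt
Reagents that add atoms: water, O
Why: TEMPO/PhI(OAc)2 oxidation in aqueous acetonitrile converts the primary alcohol via the aldehyde hydrate into the acid under near-neutral conditions that leave enone, lactone and the trisubstituted alkene untouched.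

Step 8
Reactants: 13 (4E)-6-[(3aR,7aR)-2,5-dioxo-3,4,5,7a-tetrahydro-1-benzofuran-3a(2H)-yl]-4-methylhex-4-enoic acid
Product: 14 1,3-dioxoisoindolin-2-yl (4E)-6-[(3aR,7aR)-2,5-dioxo-3,4,5,7a-tetrahydro-1-benzofuran-3a(2H)-yl]-4-methylhex-4-enoate
Conditions: N-hydroxyphthalimide, DIC, DMAP (cat.), CH2Cl2, 0 °C → rt
Reagents that add atoms: N-hydroxyphthalimide, O=C1c2ccccc2C(=O)N1O
Why: Same Steglich-type activation as in step 4, giving the redox-active ester that carries the one extra carbon to be lost as CO2.

Step 9
Reactants: 15 6-methylhept-5-en-2-one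
Product: 17 6-methylhept-5-en-1-yne, via enol phosphate 16 (not isolated)
Conditions: LDA (1.05 equiv), THF, −78 °C; ClP(O)(OEt)2, −78 °C → rt; then LDA (2.2 equiv), −78 °C → rt
Reagents that add atoms: diethyl chlorophosphate, CCOP(=O)(Cl)OCC (its atoms remain only in intermediate 16)
Why: Methyl ketone to terminal alkyne conversion: kinetic enolate formation on the methyl side and O-phosphorylation give the terminal enol phosphate, from which LDA eliminates diethyl phosphate (β-elimination), the trisubstituted alkene being inert.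

Step 10
Reactants: 17 6-methylhept-5-en-1-yne
Product: 19 (E)-1-iodo-2,6-dimethylhepta-1,5-diene, via alkenylalane 18 (not isolated)
Conditions: Me3Al (2 equiv), Cp2ZrCl2 (0.25 equiv), CH2Cl2, 0 °C → rt; then I2, THF, −30 → 0 °C
Reagents that add atoms: trimethylaluminium, C[Al](C)C; iodine, II
Why: Negishi carboalumination/iodinolysis as in step 5: syn Me–Al addition fixes the E geometry that will become C6′=C7′.

Step 11
Reactants: 14 1,3-dioxoisoindolin-2-yl (4E)-6-[(3aR,7aR)-2,5-dioxo-3,4,5,7a-tetrahydro-1-benzofuran-3a(2H)-yl]-4-methylhex-4-enoate; 19 (E)-1-iodo-2,6-dimethylhepta-1,5-diene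
Product: 20 (3aR,7aR)-3a-[(2E,6E)-3,7,11-trimethyldodeca-2,6,10-trien-1-yl]-3a,4-dihydro-1-benzofuran-2,5(3H,7aH)-dione (CNP0400313.1)
Conditions: 14 (1 equiv), 19 (2 equiv), NiCl2·6H2O (10–20 mol %), 2,2′-bipyridine, AgNO3 (sub-stoichiometric), DMF, undivided cell, (+)Mg/(−)RVC, constant current (2.5–3 F/mol), rt, argon
Reagents that add atoms: none
Why: Ni-electrocatalytic decarboxylative alkenylation (reductive cross-electrophile coupling of a redox-active ester with an alkenyl halide, the reaction type used to assemble polyene terpenoid chains): cathodically generated Ni(0)(bpy) adds oxidatively to the C–I bond of 19 with retention, low-valent nickel transfers one electron to the phthalimide ester of 14, which fragments to phthalimide anion, CO2 and the primary C5′ radical, and the alkenyl–Ni(II) captures this radical so that the resulting Ni(III) reductively eliminates the C5′–C6′ bond while the Mg anode supplies the electrons. No ring is closed and no stereocentre is formed: C3a and C7a are remote spectators, the 6′E geometry is inherited with retention from 19 (fixed by syn-carboalumination in step 10) and the 2′E geometry from 11. The step needs chemoselectivity for the N-acyloxyphthalimide over the γ-acyloxy enone and integrity of the homoallylic radical: the activated ester is reduced at a much less negative potential than a cyclohexenone, the excess of 19 keeps nickel as the alkenyl–Ni(II) species so that little Ni(0) remains to ionise the allylic C7a–O bond, the enone β-carbon C7 is shielded against Giese addition by C7a and the quaternary C3a, and 3-exo closure of the but-3-enyl-type radical is slow and degenerate. The precursor pair is simple because iodine and the extra carboxyl carbon are the only activating groups and both are expelled in the step itself, so the product is the unprotected target.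

**Compound list**

1 | 1,4-dioxaspiro[4.5]dec-6-en-8-one | O=C1C=CC2(CC1)OCCO2 | starting material
2 | tert-butyl bromoacetate | CC(C)(C)OC(=O)CBr | starting material
3 | tert-butyl 2-(8-oxo-1,4-dioxaspiro[4.5]dec-6-en-9-yl)acetate (racemic) | O=C1C=CC2(CC1CC(=O)OC(C)(C)C)OCCO2 | intermediate (not isolated)
4 | di-tert-butyl 2,2′-(8-oxo-1,4-dioxaspiro[4.5]dec-6-ene-9,9-diyl)diacetate | O=C1C=CC2(CC1(CC(=O)OC(C)(C)C)CC(=O)OC(C)(C)C)OCCO2 | intermediate
5 | di-tert-butyl 2,2′-[(8R)-8-hydroxy-1,4-dioxaspiro[4.5]dec-6-ene-9,9-diyl]diacetate | O[C@@H]1C=CC2(CC1(CC(=O)OC(C)(C)C)CC(=O)OC(C)(C)C)OCCO2 | intermediate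
6 | 2,2′-[(2R)-2-hydroxy-5-oxocyclohex-3-ene-1,1-diyl]diacetic acid | O[C@@H]1C=CC(=O)CC1(CC(=O)O)CC(=O)O | intermediate (not isolated)
7 | 2-[(3aS,7aR)-2,5-dioxo-3,4,5,7a-tetrahydro-1-benzofuran-3a(2H)-yl]acetic acid (cis-fused) | OC(=O)C[C@]12CC(=O)C=C[C@H]1OC(=O)C2 | intermediate
8 | 1,3-dioxoisoindolin-2-yl 2-[(3aR,7aR)-2,5-dioxo-3,4,5,7a-tetrahydro-1-benzofuran-3a(2H)-yl]acetate | O=C(C[C@]12CC(=O)C=C[C@H]1OC(=O)C2)ON3C(=O)c4ccccc4C3=O | intermediate
9 | pent-4-yn-1-ol | C#CCCCO | starting material
10 | dimethylaluminium alkoxide of (E)-5-(dimethylalumanyl)-4-methylpent-4-en-1-ol | C/C(CCCO[Al](C)C)=C\[Al](C)C | intermediate (not isolated)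
11 | (E)-5-iodo-4-methylpent-4-en-1-ol | OCCC/C(C)=C/I | intermediate
12 | (3aR,7aR)-3a-[(2E)-6-hydroxy-3-methylhex-2-en-1-yl]-3a,4-dihydro-1-benzofuran-2,5(3H,7aH)-dione | OCCC/C(C)=C/C[C@]12CC(=O)C=C[C@H]1OC(=O)C2 | intermediate
13 | (4E)-6-[(3aR,7aR)-2,5-dioxo-3,4,5,7a-tetrahydro-1-benzofuran-3a(2H)-yl]-4-methylhex-4-enoic acid | OC(=O)CC/C(C)=C/C[C@]12CC(=O)C=C[C@H]1OC(=O)C2 | intermediate
14 | 1,3-dioxoisoindolin-2-yl (4E)-6-[(3aR,7aR)-2,5-dioxo-3,4,5,7a-tetrahydro-1-benzofuran-3a(2H)-yl]-4-methylhex-4-enoate | O=C(CC/C(C)=C/C[C@]12CC(=O)C=C[C@H]1OC(=O)C2)ON3C(=O)c4ccccc4C3=O | intermediate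
15 | 6-methylhept-5-en-2-one | CC(=O)CCC=C(C)C | starting material
16 | diethyl 6-methylhepta-1,5-dien-2-yl phosphate | C=C(CCC=C(C)C)OP(=O)(OCC)OCC | intermediate (not isolated)
17 | 6-methylhept-5-en-1-yne | C#CCCC=C(C)C | intermediate
18 | [(1E)-2,6-dimethylhepta-1,5-dien-1-yl]dimethylalane | CC(C)=CCC/C(C)=C/[Al](C)C | intermediate (not isolated)
19 | (E)-1-iodo-2,6-dimethylhepta-1,5-diene | CC(C)=CCC/C(C)=C/I | intermediate
20 | (3aR,7aR)-3a-[(2E,6E)-3,7,11-trimethyldodeca-2,6,10-trien-1-yl]-3a,4-dihydro-1-benzofuran-2,5(3H,7aH)-dione | CC(C)=CCC/C(C)=C/CC/C(C)=C/C[C@]12CC(=O)C=C[C@H]1OC(=O)C2 | target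

**Step count and risks**

Total step count: 11. Longest linear sequence: 8 steps (1, 2, 3, 4, 6, 7, 8, 11).

Steps most likely to fail:

Step 11. If nickel capture of the homoallylic C5′ radical is slow, the radical can close reversibly onto C3′ (3-exo) and reopen with loss of the 2′E geometry, or be reduced to the C5′–H compound. The fallback sets out from 8 and returns at 20; the C5′–C6′ bond is then bought instead of made. Purchased (E)-geranylacetone F1 is taken through the sequence of step 9 (LDA; ClP(O)(OEt)2; LDA) via the enol phosphate F2 to (5E)-6,10-dimethylundeca-5,9-dien-1-yne F3. Zirconium-catalysed carboalumination (Me3Al, Cp2ZrCl2, CH2Cl2) gives the alkenylalane F4, and iodine then gives (1E,5E)-1-iodo-2,6,10-trimethylundeca-1,5,9-triene F5. Electro-coupling of F5 with the core ester 8 under the conditions of step 6 forms C1′–C2′ through a radical that has no alkene within reach and gives 20 directly; steps 5 to 8 fall away.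

Step 6. The neopentyl-type C1′ radical (next to the quaternary C3a) is captured slowly, so consumption of the core by the reducing medium can outrun coupling: nickel-mediated ionisation of the allylic C7a–O bond, or Giese addition of the radical to C7 of a second molecule. The fallback sets out from 7 and returns at 12; the enone is moved to another oxidation level for the coupling. Conjugate addition of thiophenol (Et3N, CH2Cl2) to C7 of 7 gives the 7-phenylsulfanyl keto acid F6 (core centres unchanged, C7 configuration open), in which there is no enone and the lactone C–O bond is no longer allylic. N-Hydroxyphthalimide/DIC converts it into the phthalimide ester F7, and electro-coupling with 11 as in step 6 gives the sulfide alcohol F8. NaIO4 (MeOH/H2O, 0 °C) oxidises sulfur only and gives the sulfoxide F9, which on gentle warming (toluene, 60 °C, CaCO3) loses benzenesulfenic acid towards the acidic C6–H and returns enone 12.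

Step 2. Facial discrimination may be poor, because the two flanks of the C8 carbonyl (vinyl C7 and quaternary C9) may not differ enough for the oxazaborolidine, or the sense may be opposite to the one expected. The fallback sets out from 4 and returns at 5; it replaces asymmetric catalysis by classical resolution. Luche reduction (NaBH4, CeCl3·7H2O, MeOH, 0 °C) gives the racemic alcohol F10. Esterification with (S)-2-methoxy-2-phenylacetic acid (DCC, DMAP, CH2Cl2) gives the (S)-O-methylmandelate of the 8R alcohol F11 and the (S)-O-methylmandelate of the 8S alcohol F12, which are separated by chromatography or crystallisation. Methanolysis of F11 (K2CO3, MeOH) returns 5 with tert-butyl esters and ketal untouched.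

**Further compounds**

F1 | step 11 | (E)-geranylacetone, (5E)-6,10-dimethylundeca-5,9-dien-2-one (purchased) | CC(=O)CC/C=C(\C)CCC=C(C)C
F2 | step 11 | diethyl (5E)-6,10-dimethylundeca-1,5,9-trien-2-yl phosphate | C=C(CC/C=C(\C)CCC=C(C)C)OP(=O)(OCC)OCC
F3 | step 11 | (5E)-6,10-dimethylundeca-5,9-dien-1-yne | C#CCC/C=C(\C)CCC=C(C)C
F4 | step 11 | dimethyl[(1E,5E)-2,6,10-trimethylundeca-1,5,9-trien-1-yl]alane | CC(C)=CCC/C(C)=C/CC/C(C)=C/[Al](C)C
F5 | step 11 | (1E,5E)-1-iodo-2,6,10-trimethylundeca-1,5,9-triene | CC(C)=CCC/C(C)=C/CC/C(C)=C/I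
F6 | step 6 | 2-[2,5-dioxo-7-(phenylsulfanyl)hexahydro-1-benzofuran-3a(2H)-yl]acetic acid (cis-fused, ring-fusion centres as in 7, C7 open) | OC(=O)C[C@]12CC(=O)CC(Sc3ccccc3)[C@H]1OC(=O)C2
F7 | step 6 | 1,3-dioxoisoindolin-2-yl ester of F6 | O=C(C[C@]12CC(=O)CC(Sc3ccccc3)[C@H]1OC(=O)C2)ON4C(=O)c5ccccc5C4=O
F8 | step 6 | 3a-[(2E)-6-hydroxy-3-methylhex-2-en-1-yl]-7-(phenylsulfanyl)hexahydro-1-benzofuran-2,5-dione (ring-fusion centres as in 12, C7 open) | OCCC/C(C)=C/C[C@]12CC(=O)CC(Sc3ccccc3)[C@H]1OC(=O)C2
F9 | step 6 | S-oxide (sulfoxide) of F8 | OCCC/C(C)=C/C[C@]12CC(=O)CC(S(=O)c3ccccc3)[C@H]1OC(=O)C2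
F10 | step 2 | racemic di-tert-butyl 2,2′-(8-hydroxy-1,4-dioxaspiro[4.5]dec-6-ene-9,9-diyl)diacetate | OC1C=CC2(CC1(CC(=O)OC(C)(C)C)CC(=O)OC(C)(C)C)OCCO2
F11 | step 2 | (2S)-2-methoxy-2-phenylacetate of the 8R alcohol 5 | CO[C@H](C(=O)O[C@@H]1C=CC2(CC1(CC(=O)OC(C)(C)C)CC(=O)OC(C)(C)C)OCCO2)c3ccccc3
F12 | step 2 | (2S)-2-methoxy-2-phenylacetate of the 8S alcohol | CO[C@H](C(=O)O[C@H]1C=CC2(CC1(CC(=O)OC(C)(C)C)CC(=O)OC(C)(C)C)OCCO2)c3ccccc3
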